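**Starting material.** The north-east run cannot have turned its whole charge of starting material into target. Its reading of 22.5% at 25.0 h stands for 0.00810 M of starting material, less than the 0.036 M charged, and the runs give no reading of partner, which was charged at 0.054 M. Yet its rate falls.

the same everywhere: free catalyst 18 µM

|  | starting material | second substrate | partner | protic impurity | remark | time |
|---|---|---|---|---|---|---|
| north-west | 0.036 M | 0.072 M | 0.054 M | 0.72 mM | run made earlier |  |
| north-east | 0.036 M | 0.10 M | 0.054 M | 0.72 mM | run made earlier |  |
| north | 0.036 M | 0.16 M | 0.054 M | 0.72 mM | run made earlier |  |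
| elm | 0.036 M | 0.0720 M | 0.0540 M | 0.720 mM | everything together in a closed stirred flask, run for 25 h | 25 h |
| maple | 0.036 M | 0.0720 M | 0.0540 M | 0.720 mM | a single well-mixed tank run continuously and read at steady state, 25 h in it on average |  |
| birch | 0.036 M (fed, over 25.0 h) | 0.0720 M | 0.0540 M | 0.720 mM | a stirred flask in which starting material is dosed at a steady rate over 25.0 h without added volume, worked up at 25 h | 25 h |
| cedar | 0.036 M | 0.0720 M | 0.0540 M (fed, over 25.0 h) | 0.720 mM | a stirred flask in which partner is dosed at a steady rate over 25.0 h without added volume, worked up at 25 h | 25 h |

| run | time / h | target / % |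
|---|---|---|
| north-west | 1.33 | 2.5 |
| north-west | 3.00 | 6.5 |
| north-west | 6.00 | 10.5 |
| north-west | 15.0 | 20.8 |
| north-east | 3.00 | 6.1 |
| north-east | 8.00 | 13.7 |
| north-east | 15.0 | 19.2 |
| north-east | 25.0 | 22.5 |
| north | 2.00 | 3.8 |
| north | 5.00 | 7.6 |
| north | 10.0 | 13.7 |
| north | 25.0 | 21.3 |

(scatter of a reading: 0.5 percentage points)

- the stated concentrations are those of everything mixed, before any reaction; amounts are the same in each set-up
- the analysis behind the earlier runs scatters by 0.5 percentage points, standard deviation
- the feed brings no volume worth counting
- the earlier runs were made in a closed, stirred flask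

1. the set-up with the highest amount of target at the outlet or at the end, in percent of the starting material put in ("none" if the first two lie within 2 percentage points) (elm / maple / birch / cedar / none)
2. amount of target at the outlet or at the end, in percent of the starting material put in, elm
3. amount of target at the outlet or at the end, in percent of the starting material put in, maple
4. amount of target at the outlet or at the end, in percent of the starting material put in, birch
5. amount of target at the outlet or at the end, in percent of the starting material put in, cedar

**Two times.** In the north-east run, target forms at 0.0152 h⁻¹ of the charge between 3.00 h and 8.00 h, then at 0.00330 h⁻¹ between 15.0 h and 25.0 h. Read as an exponential fall, these give a fade time, the first-order lifetime of the rate, of 9.49 h, and a starting rate of 0.0271 h⁻¹. The other time is the dosing time, 25.0 h, and the ratio of the two is 2.63.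

**The reckoning.** The runs hold partner at one charge, so they cannot name what fades. This reckoning takes it to be partner, with the rate first order in partner and in starting material. A first-order loss takes the same share of any charge, leaving 7.18% after 25.0 h. Integrating the rate gives elm 23.9%, maple 18.7%, birch 7.23% and cedar 16.7%.

**The forecast.** It reads “This looks like catalyst death” and gives elm 25%, maple 17%, birch 10% and cedar 11%, with elm best. It parts from the reckoning at cedar.

**The result.** Elm gives 24.4%, maple 21.4%, birch 11.2% and cedar 20.7%, so elm is best.

    starting material + free catalyst ⇌ catalyst intermediate A (K = 53.0 M⁻¹, k = 0.870 M⁻¹ s⁻¹)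
    partner + catalyst intermediate A → free catalyst + target (k = 0.940 M⁻¹ s⁻¹)
    second substrate + free catalyst ⇌ catalyst intermediate B (K = 5.30 M⁻¹, k = 0.370 M⁻¹ s⁻¹)
    partner + catalyst intermediate B → free catalyst + second product (k = 0.260 M⁻¹ s⁻¹)
    starting material + protic impurity → quenched substrate (k = 0.00250 M⁻¹ s⁻¹)
    partner → decomposed reagent (k = 2.50 × 10⁻⁵ s⁻¹)
    partner ⇌ dormant form (K = 0.650, k = 2.10 × 10⁻⁶ s⁻¹)

**Neighbour flask.** The fade time leaves 7.18% of a charge after 25.0 h, and elm holds 4.94% of its partner at 25.0 h, birch 5.93%. The neighbour is birch with 0.092 M of partner, and the same reckoning gives it the same 7.18%. It holds 6.29% of its own charge at 25.0 h. Its target reaches 15.5%, more than the 11.2% of birch.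

The numbers in the tables are simulated on assumed constants; scatter was added.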